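**Time and readings.** Time was the setting asked about, and the flask repeated the summer run, so its readings served directly.

| setting | summer | dusk | flask |
|---|---|---|---|
| starting material | 16 mM | 16 mM | 16 mM |
| reagent in the second phase | 32 mM | 48 mM | 32.0 mM |
| remark | the very flask that is asked about, followed so far | run made earlier |  |
| time |  |  | 30 min |
| volume of the second phase over the first |  |  | 1.0 |

- summer (time / min: product / %, starting material / %): 0.833: 8.9, 90.5; 1.33: 13.3, 86.6; 2.50: 18.7, 81.5; 5.00: 17.8, 82.0; 10.0: 11.9, 87.7
- dusk (time / min: product / %, starting material / %): 0.833: 13.3, 86.3; 2.00: 23.6, 76.7; 4.00: 22.8, 77.8; 10.0: 15.0, 85.4; 20.0: 8.9, 91.3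

(readings scatter by 0.5 percentage points)

- in the second phase: reagent in the second phase; everything else is in the first
- charges count per volume of the first phase; a concentration in a rate is the amount of a species over the volume of its own phase; every rate counts per litre of the first phase
- the earlier runs hold the two phases in the same ratio of volumes as the flask asked about

* the moment within 30 min at which there is most product
* the amount of product, in percent of the starting material charged, at that time

**The rise.** With P the product as a fraction of the charge and t the time, the summer run started at a slope of 0.107 /min. At that slope it would have reached 18.7% by 1.75 min, but that reading came at 2.50 min, so the curve had already bent. I placed the top between 2.50 min and 5.00 min, a little above 18.7%.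

**The tail.** At 10.0 min, product and starting material summed to 99.6%, so starting material was returning as product fell. First-order constants read 0.0805 /min in the summer run between 5.00 min and 10.0 min, and 0.0522 /min in the dusk run between 10.0 min and 20.0 min. I therefore let P fall at s times P squared, an apparent second-order law. Integrated, the reciprocal of P climbs linearly with time, and its slope is the reciprocal slope s, 0.557 /min in the summer run. The dusk run gave 0.457 /min, a closer pair than the two first-order constants. Carried on from 10.0 min, s put the flask at 5.12% by 30 min.

**The forecast.** It gave 19.2% at 3.2 min, reasoning that “The 2.5 and 5 min readings (18.7, 17.8) bracket the peak”.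

**The result.** The flask peaked at 18.9% at 3.08 min, close to the forecast, and still held 17.9% at 4.62 min, so its top is a broad one. At 30.0 min it held 5.19%, against the 5.12% that s gave.

    reagent in the reaction phase ⇌ reagent in the second phase, rate k1*([reagent in the reaction phase] - [reagent in the second phase]/K1) per volume of the first phase (partition coefficient = 1.20, kL = 0.00792 /s)
    starting material + reagent in the reaction phase ⇌ product (K = 33.0 /M, k = 0.855 /M/s)
    2 reagent in the reaction phase → homo dimer (k = 0.483 /M/s)

**Second flask.** Read at 2.0 h, the same flask should hold 1.44% by s. The computed value is 1.33%.

The numbers in the tables are calculated on assumed constants; scatter was added.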